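**Retrosynthetic overview**
1. The last operations are peripheral: C11–OH by 1,2-reduction of a C4 formyl group, the Z-coumarate on O7 by esterification and Suzuki coupling, the acyl acetal by acylation of a C1 lactol. This leads back to tricyclic lactol 16.
2. The pyran ring is formed second (O2–C1): a C1 aldehyde is captured by the enol of a malondialdehyde unit on C4, released from a bis-thioester.
3. The cyclopentane is formed first, in the key step: C8–C9 by intramolecular aldol addition, preceded in the same flask by C4–C5 Michael addition of a dithiomalonate to an enal.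
4. Enabling feature: C1–C9–C8(OH) is a β-hydroxy-aldehyde (aldol) retron, and C8 with its oxygenated neighbours C7 and C10 is a dihydroxyacetone carbonyl. Held in a 1,3-dioxan-5-one ring, this ketone passes the C7 configuration on to C8 and C9; C5, β to C1, is the Michael terminus.
5. C7 is set by SAMP-hydrazone allylation of 2,2-dimethyl-1,3-dioxan-5-one; cross-metathesis supplies the enal.

Key step: step 6

Remark on numbering: iridoid numbering is used for all ring compounds (C1 acetal carbon, O2, C3, C4 bearing C11, C5, C6, C7, C8 bearing C10, C9); "β" means the side of H-5 and H-9. The target is (1S,5S,7S,8R,9S).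
Assumption: the acyl group in the target is (R)-3-methylpentanoyl; (R)-3-methylpentanoic acid and (Z)-3-iodoacrylic acid are taken as purchasable. Lactols are drawn as the 1β-anomer, and the C=N geometry of hydrazone 6 is left open.

**Route**

Step 1
Reactants: 1 2,2-dimethyl-1,3-dioxan-5-one; 2 SAMP
Product: 3 SAMP hydrazone of 1
Conditions: benzene, reflux, water separator
Reagents that add atoms: none
Why: Condensation of the ketone with the 1,1-disubstituted hydrazine (hydrazone formation) should be clean and forms no stereocentre.

Step 2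
Reactants: 3 SAMP hydrazone; 4 allyl bromide
Product: 6 (4S)-allylated SAMP hydrazone, via lithium azaenolate 5 (not isolated)
Conditions: t-BuLi, THF, −78 °C; then 4, −100 °C → rt
Reagents that add atoms: none
Why: SAMP-hydrazone α-alkylation, in which the methoxy-chelated lithium azaenolate should be allylated anti to the pyrrolidine substituent, sets the future C7 as (S) under auxiliary control.

Step 3
Reactants: 6 allylated SAMP hydrazone
Product: 7 (4S)-4-allyl-2,2-dimethyl-1,3-dioxan-5-one
Conditions: sat. aq. oxalic acid, Et2O, rt
Reagents that add atoms: water, O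
Why: Biphasic oxalic acid hydrolysis of the hydrazone should free the ketone without opening the acetonide, epimerising the α-centre or touching the alkene (which rules out ozonolytic cleavage).

Step 4
Reactants: 7 allyl dioxanone; 8 (E)-crotonaldehyde
Product: 9 (2E)-4-[(4S)-2,2-dimethyl-5-oxo-1,3-dioxan-4-yl]but-2-enal
Conditions: 8 (5 equiv), 2nd-generation Ru isopropoxybenzylidene metathesis catalyst (5 mol%), CH2Cl2, 40 °C
Reagents that add atoms: none
Why: Olefin cross-metathesis of the unhindered terminal alkene with an excess of the electron-poor partner should give the E-enal, and the ketone α-centre is not involved.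

Step 5
Reactants: 10 malonyl dichloride; 11 ethanethiol
Product: 12 S,S'-diethyl dithiomalonate
Conditions: 11 (2.1 equiv), pyridine, CH2Cl2, 0 °C → rt
Reagents that add atoms: none
Why: Acylation of the thiol by the bis-acid chloride (nucleophilic acyl substitution) gives a soft, acidic malonate equivalent whose two thioesters can later be reduced to aldehydes.

Step 6
Reactants: 9 enal ketone; 12 S,S'-diethyl dithiomalonate
Product: 14 cyclopentane aldol (C9–CHO, C8–OH, C5–CH(COSEt)2, O7/O10 acetonide), via catalyst-bound enamine 13 (not isolated)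
Conditions: 12 (1.2 equiv), (R)-α,α-diphenylprolinol trimethylsilyl ether (20 mol%), PhCO2H (20 mol%), toluene, 0 °C → rt; short silica plug
Reagents that add atoms: none
Why: The amine condenses with the enal of 9 to an E-iminium ion whose diphenyl(silyloxy)methyl group blocks one face, so the dithiomalonate carbanion adds to C5 from the open face (C4–C5 bond, C5 set S by the catalyst), and the resulting enamine 13 attacks the C8 ketone before hydrolysis releases 14 and the catalyst. The closest known reaction type is the amine-catalysed iminium–enamine domino Michael/intramolecular aldol sequence that builds cyclopentanecarbaldehydes. The cyclopentane C5–C6–C7–C8–C9 is closed by a 5-(enolexo)-exo-trig aldol addition, C8–C9 being the ring-closing bond. C8 is controlled by the dioxanone ring: the tether from C7 can reach the ring carbonyl only on its own face, so the 5/6 junction is cis and the new hydroxyl is trans to O7, which relays the C7 centre. C9 is controlled by the same bicycle, the bulky enamine carbon C1 taking the convex face next to the C8 oxygen and away from C10 and the acetonide, and as an aldehyde α-centre it can still equilibrate to this position. The step needs 1,4- over 1,2-addition and activation of the aldehyde but not the ketone; the soft thiomalonate secures the first, and the hindered amine, which should not form an enamine with the α,α'-dioxygenated ketone (so C7 is not epimerised), secures the second.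

Step 7
Reactants: 14 cyclopentane aldol
Product: 16 tricyclic lactol (1β-OH, 4-CHO, 8α-OH, O7/O10 acetonide), via trialdehyde 15 (not isolated)
Conditions: Et3SiH (6 equiv), 10% Pd/C, acetone, rt; filtration
Reagents that add atoms: none
Why: Fukuyama reduction converts both thioesters into aldehydes without touching the C1 aldehyde or the tertiary alcohol, and the enol of the resulting 2-substituted malondialdehyde adds to the C1 aldehyde to close the dihydropyran (lactolisation), C1 settling under thermodynamic control with OH trans to the fully substituted C8 as in iridoid aglycones.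

Step 8
Reactants: 16 tricyclic lactol; 17 (R)-3-methylpentanoic acid
Product: 18 C1 acyl acetal (1β-O-(R)-3-methylpentanoyl)
Conditions: 17 (1.2 equiv), DCC, DMAP (0.1 equiv), CH2Cl2, 0 °C
Reagents that add atoms: none
Why: Steglich esterification acylates the hemiacetal hydroxyl, the only acylable OH since C8–OH is tertiary, and should trap the predominant 1β-lactol so that C1 is fixed with O trans to C8.

Step 9
Reactants: 18 C1 acyl acetal
Product: 19 7,8,10-triol
Conditions: AcOH/THF/H2O (3:1:1), 35 °C
Reagents that add atoms: none
Why: Acid-catalysed acetal hydrolysis should remove the six-membered acetonide while the C1 acyl acetal survives, because ring oxygen O2 is tied up as a vinylogous formate (O2–C3=C4–CHO) and supports an oxocarbenium ion at C1 poorly.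

Step 10
Reactants: 19 triol
Product: 20 C10 TBS ether
Conditions: TBSCl (1.1 equiv), imidazole, DMF, 0 °C
Reagents that add atoms: tert-butyldimethylsilyl chloride, CC(C)(C)[Si](C)(C)Cl
Why: Silylation with TBSCl and imidazole is selective for the primary C10–OH over the hindered secondary C7–OH and the tertiary C8–OH.

Step 11
Reactants: 20 C10 TBS ether; 21 (Z)-3-iodoacrylic acid
Product: 22 C7 (Z)-3-iodoacrylate
Conditions: 21 (1.5 equiv), DCC, DMAP (5 mol%), CH2Cl2, −20 → 0 °C, dark
Reagents that add atoms: none
Why: Steglich esterification of the only remaining acylable hydroxyl (C7–OH) at low temperature with little DMAP should keep the Z geometry of the iodoacrylate.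

Step 12
Reactants: 22 C7 (Z)-3-iodoacrylate; 23 (4-hydroxyphenyl)boronic acid
Product: 24 C7 (Z)-p-coumarate
Conditions: 23 (1.5 equiv), Pd2(dba)3 (2.5 mol%), P(t-Bu)3·HBF4 (6 mol%), KF (3 equiv), THF, rt, dark
Reagents that add atoms: none
Why: Suzuki–Miyaura coupling of a vinyl iodide proceeds with retention of alkene geometry, and fluoride as base at room temperature should spare the acyl acetal, both esters and the silyl ether.

Step 13
Reactants: 24 C7 (Z)-p-coumarate
Product: 25 C10 alcohol (11-aldehyde)
Conditions: HF·pyridine, pyridine, THF, 0 °C → rt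
Reagents that add atoms: none
Why: Buffered fluoride-mediated desilylation cleaves the primary silyl ether while the pyran is still deactivated by the C4 formyl group, and the non-basic medium should prevent acyl migration from O7 to O10.

Step 14
Reactants: 25 C10 alcohol (11-aldehyde)
Product: 26 target CNP0217341.1
Conditions: NaBH4, CeCl3·7H2O, MeOH/THF, −78 → −40 °C; acetone, then pH 7 buffer
Reagents that add atoms: none
Why: Luche reduction should reduce the vinylogous formate aldehyde 1,2-selectively to the C11 allylic alcohol at low temperature without touching the acyl acetal, the two esters or the Z-enoate.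

**Compound list**
1 | 2,2-dimethyl-1,3-dioxan-5-one | CC1(C)OCC(=O)CO1 | starting material
2 | SAMP, (S)-1-amino-2-(methoxymethyl)pyrrolidine | COC[C@@H]1CCCN1N | starting material
3 | (S)-N-(2,2-dimethyl-1,3-dioxan-5-ylidene)-2-(methoxymethyl)pyrrolidin-1-amine | COC[C@@H]1CCCN1N=C1COC(C)(C)OC1 | intermediate
4 | allyl bromide | C=CCBr | starting material
5 | lithium azaenolate of 3 | COC[C@@H]1CCCN1N([Li])C1=COC(C)(C)OC1 | intermediate
6 | (S)-N-[(4S)-2,2-dimethyl-4-(prop-2-en-1-yl)-1,3-dioxan-5-ylidene]-2-(methoxymethyl)pyrrolidin-1-amine | COC[C@@H]1CCCN1N=C1COC(C)(C)O[C@H]1CC=C | intermediate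
7 | (4S)-2,2-dimethyl-4-(prop-2-en-1-yl)-1,3-dioxan-5-one | C=CC[C@@H]1OC(C)(C)OCC1=O | intermediate
8 | (E)-crotonaldehyde | C/C=C/C=O | starting material
9 | (2E)-4-[(4S)-2,2-dimethyl-5-oxo-1,3-dioxan-4-yl]but-2-enal | O=C/C=C/C[C@@H]1OC(C)(C)OCC1=O | intermediate
10 | malonyl dichloride | O=C(Cl)CC(=O)Cl | starting material
11 | ethanethiol | CCS | starting material
12 | S,S'-diethyl propanebis(thioate) | CCSC(=O)CC(=O)SCC | intermediate
13 | E-enamine of the Michael adduct with the (R)-diphenylprolinol silyl ether catalyst (C5 S, C7 S, ketone still open) | CCSC(=O)C(C(=O)SCC)[C@H](/C=C/N1CCC[C@@H]1C(O[Si](C)(C)C)(c1ccccc1)c1ccccc1)C[C@@H]1OC(C)(C)OCC1=O | intermediate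
14 | S,S'-diethyl 2-[(4aR,5S,6S,7aS)-5-formyl-4a-hydroxy-2,2-dimethylhexahydrocyclopenta[d][1,3]dioxin-6-yl]propanebis(thioate) | CCSC(=O)C(C(=O)SCC)[C@H]1C[C@@H]2OC(C)(C)OC[C@]2(O)[C@H]1C=O | intermediate
15 | 2-[(4aR,5S,6S,7aS)-5-formyl-4a-hydroxy-2,2-dimethylhexahydrocyclopenta[d][1,3]dioxin-6-yl]propanedial | O=CC(C=O)[C@H]1C[C@@H]2OC(C)(C)OC[C@]2(O)[C@H]1C=O | intermediate
16 | iridoid lactol: 1β,8α-dihydroxy, C4 formyl (C11 aldehyde), O7/O10 isopropylidene (O7 and C10 β), H-5β, H-9β | O[C@@H]1OC=C(C=O)[C@H]2C[C@@H]3OC(C)(C)OC[C@]3(O)[C@@H]12 | intermediate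
17 | (R)-3-methylpentanoic acid | CC[C@@H](C)CC(=O)O | starting material
18 | 1β-O-[(R)-3-methylpentanoyl] derivative of 16 | CC[C@@H](C)CC(=O)O[C@@H]1OC=C(C=O)[C@H]2C[C@@H]3OC(C)(C)OC[C@]3(O)[C@@H]12 | intermediate
19 | 1β-O-[(R)-3-methylpentanoyl]-7β,8α,10-trihydroxy iridoid 11-aldehyde | CC[C@@H](C)CC(=O)O[C@@H]1OC=C(C=O)[C@H]2C[C@H](O)[C@](O)(CO)[C@@H]12 | intermediate
20 | 10-O-TBS ether of 19 | CC[C@@H](C)CC(=O)O[C@@H]1OC=C(C=O)[C@H]2C[C@H](O)[C@](O)(CO[Si](C)(C)C(C)(C)C)[C@@H]12 | intermediate
21 | (Z)-3-iodoprop-2-enoic acid | OC(=O)/C=C\I | starting material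
22 | 7-O-[(Z)-3-iodoacryloyl] derivative of 20 | CC[C@@H](C)CC(=O)O[C@@H]1OC=C(C=O)[C@H]2C[C@H](OC(=O)/C=C\I)[C@](O)(CO[Si](C)(C)C(C)(C)C)[C@@H]12 | intermediate
23 | (4-hydroxyphenyl)boronic acid | OB(O)c1ccc(O)cc1 | starting material
24 | 7-O-[(Z)-p-coumaroyl]-10-O-TBS iridoid 11-aldehyde | CC[C@@H](C)CC(=O)O[C@@H]1OC=C(C=O)[C@H]2C[C@H](OC(=O)/C=C\c3ccc(O)cc3)[C@](O)(CO[Si](C)(C)C(C)(C)C)[C@@H]12 | intermediate
25 | 7-O-[(Z)-p-coumaroyl]-8α,10-dihydroxy iridoid 11-aldehyde | CC[C@@H](C)CC(=O)O[C@@H]1OC=C(C=O)[C@H]2C[C@H](OC(=O)/C=C\c3ccc(O)cc3)[C@](O)(CO)[C@@H]12 | intermediate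
26 | CNP0217341.1, (1S,5S,7S,8R,9S) in iridoid numbering | CC[C@@H](C)CC(=O)O[C@@H]1OC=C(CO)[C@H]2C[C@H](OC(=O)/C=C\c3ccc(O)cc3)[C@](O)(CO)[C@@H]12 | target

**Step count**
Total: 14 steps. Longest linear sequence: 13 steps (1–4, then 6–14); step 5 is a one-step branch.

**Steps most likely to fail**

Step 6. Enamine 13 may be hydrolysed before it closes the ring, the β-hydroxy aldehyde may lose water on the amine, or C7 may epimerise before the aldol locks it. The fallback makes the two C–C bonds separately and the rings in the opposite order. It sets out from 9 and 12: the conjugate addition would be run alone with the same catalyst in aqueous ethanol at −20 °C, where protonation of the enamine should outrun cyclisation, to give the open Michael adduct F1. Fukuyama reduction (Et3SiH, Pd/C, acetone) would then give the monocyclic lactol ketone F2 with the pyran ring already in place. DBU (0.2 equiv, MeCN, 0 °C) would close the C8–C9 bond by a base-mediated intramolecular aldol addition of the ring-opened C1 aldehyde onto the dioxanone carbonyl under thermodynamic control, with the cis-fused lactol as the expected sink. The route is rejoined at 16.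

Step 9. The C1 acyl group may be lost or migrate, or the enol ether may be hydrated, during the acidic hydrolysis. The fallback exchanges the tether for a fluoride-labile one before the acyl acetal exists. It sets out from 16: aqueous acetic acid would give the tetrahydroxy lactol F4, and tBu2Si(OTf)2 with 2,6-lutidine (DMF, −40 °C) should bridge the 1,3-diol O7/O10 to give the silylene lactol F5. Steglich acylation with 17, as in step 8, would give the silylene acyl acetal F6, and HF·pyridine in THF/pyridine would remove the silylene without aqueous acid. The route is rejoined at 19.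

Step 8. Both lactol anomers, or the ring-opened enol form, may be acylated, giving poor control of C1. The fallback replaces acylation of the hydroxyl by substitution at C1. It sets out from 16: Cl3CCN with catalytic DBU (CH2Cl2, 0 °C) would give the trichloroacetimidate F3. Treatment with acid 17 and catalytic TMSOTf (CH2Cl2, −40 °C) should then deliver the carboxylate to the oxocarbenium ion on the face opposite the fully substituted C8. The route is rejoined at 18.

**Further compounds**
F1 | step 6 | S,S'-diethyl 2-[(2S)-1-[(4S)-2,2-dimethyl-5-oxo-1,3-dioxan-4-yl]-4-oxobutan-2-yl]propanebis(thioate) | CCSC(=O)C(C(=O)SCC)[C@H](CC=O)C[C@@H]1OC(C)(C)OCC1=O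
F2 | step 6 | 2-hydroxy-4-{[(4S)-2,2-dimethyl-5-oxo-1,3-dioxan-4-yl]methyl}-3,4-dihydro-2H-pyran-5-carbaldehyde (C5 S, anomers) | OC1C[C@H](C[C@@H]2OC(C)(C)OCC2=O)C(C=O)=CO1
F3 | step 8 | 1β-O-trichloroacetimidate of 16 | ClC(Cl)(Cl)C(=N)O[C@@H]1OC=C(C=O)[C@H]2C[C@@H]3OC(C)(C)OC[C@]3(O)[C@@H]12
F4 | step 9 | 1β,7β,8α,10-tetrahydroxy iridoid 11-aldehyde | O[C@@H]1OC=C(C=O)[C@H]2C[C@H](O)[C@](O)(CO)[C@@H]12
F5 | step 9 | 7,10-O-(di-tert-butylsilylene) derivative of F4 | O[C@@H]1OC=C(C=O)[C@H]2C[C@@H]3O[Si](C(C)(C)C)(C(C)(C)C)OC[C@]3(O)[C@@H]12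
F6 | step 9 | 1β-O-[(R)-3-methylpentanoyl] derivative of F5 | CC[C@@H](C)CC(=O)O[C@@H]1OC=C(C=O)[C@H]2C[C@@H]3O[Si](C(C)(C)C)(C(C)(C)C)OC[C@]3(O)[C@@H]12
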